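The examiner sets down the earlier runs and one new flask, and asks what that flask holds at 4.0 min.

| flask | starting material | reagent | free catalyst | remark | time |
|---|---|---|---|---|---|
| north-east | 0.12 M | 0.70 equiv (in portions, 4) | 0.16 mol% | run made earlier; portions every 1.0 s |  |
| south-east | 0.46 M | 0.70 equiv (in portions, 4) | 0.16 mol% | run made earlier; portions every 1.0 s |  |
| west | 0.23 M | 0.70 equiv (in portions, 4) | 0.24 mol% | run made earlier; portions every 1.0 s |  |
| flask | 0.23 M | 0.700 equiv (in portions, 4) | 0.16 mol% | the portions of reagent follow each other after 1.0 s, the first at the start | 4.0 min |

- north-east (time / min: product / %, starting material / %): 0.200: 11, 87; 0.333: 24, 76; 0.667: 41, 57; 1.33: 64, 36; 2.50: 68, 31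
- south-east (time / min: product / %, starting material / %): 0.500: 55, 44; 1.00: 74, 33; 1.33: 70, 32; 2.00: 71, 30; 2.50: 67, 29
- west (time / min: product / %, starting material / %): 0.500: 62, 39; 1.00: 68, 31; 1.33: 73, 32; 2.00: 72, 28; 2.50: 70, 28

(each reading ± 2 percentage points)

- a reading or a percentage of product counts all its forms, free or not

- how much product the flask holds at 4.0 min, in percent of the starting material charged
- how much starting material the flask holds at 4.0 min, in percent of the starting material charged

Where do the earlier runs stop? Near one place. Their last readings of starting material, at 2.50 min, are 31%, 29% and 28%, although the concentration went from 0.12 M to 0.46 M and the loading from 0.16 mol% to 0.24 mol%.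

What do you carry to the next flask? A ratio, not a rate. Divide the rate at which starting material goes by the rate at which reagent goes, and time drops out. What stays is the consumption per equivalent: the fraction of starting material gone at the stop, divided by the equivalents of reagent charged. From the mean of those last readings it comes to 1.01, with 2 percentage points of scatter on each reading: about one starting material per reagent.

And for this flask? With 0.700 equiv, I reckon 70.7% of the starting material gone, so 29.3% remains. I count what has gone as product, and late product readings of 68%, 67% and 70% allow that.

But has it reached its stop by then? The north-east run, at the same loading and half the concentration, reads 36% starting material at 1.33 min and 31% at 2.50 min. That is well before 4.0 min. The south-east run, more concentrated than the flask, is down to 44% starting material by 0.500 min.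

The forecast says 69.5% product and 29.5% starting material, holding that “the reaction should stop near 70% product and 30% starting material”. My product figure stands 1.2 points above it.

At 4.0 min the flask holds 70.0% product and 30.0% starting material.

    reagent + free catalyst ⇌ catalyst intermediate A (K = 6.00 L mol⁻¹, k = 370 L mol⁻¹ s⁻¹)
    catalyst intermediate A ⇌ catalyst intermediate B (K = 21.0, k = 290 s⁻¹)
    catalyst intermediate B → by-product + catalyst intermediate C (k = 31.0 s⁻¹)
    starting material + catalyst intermediate C → catalyst intermediate D (k = 320 L mol⁻¹ s⁻¹)
    catalyst intermediate D → free catalyst + product (k = 57.0 s⁻¹)
    crystals ⇌ product, rate k6*(cs6 - [product]) while solid is left; crystals form when [product] > cs6 (solubility = 6.20 mM, k = 2.00 s⁻¹)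

At that time 0% of the charged reagent is left in the flask against 30% of the starting material: reagent is the limiting reagent. The consumption per equivalent of this flask comes to 1.00. For a flask like this one but charged with 0.420 equiv of reagent, the 1.01 read from the earlier runs gives 42.4% product, and that flask holds 42.0% at 4.0 min.

Readings and results were generated by integration for substances that don't exist; noise was put on by code.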